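**Strategy.** Atoms are numbered O1–O2–C3–C4–C4a–O5–C6–C7–C7a. The 1,2-dioxane is disconnected into a C–O–O unit (C3 with O2–O1, as a silylperoxycarbenium ion from a methyl ketone peroxyketal) and the three-carbon unit C4–C4a–C7a, supplied by (R)-4-isopropenyl-β-lactone. In one operation the alkene CH2 bonds to C3, the C4a cation is trapped as a 1,2-dioxolane, and release of β-lactone strain drives a dyotropic shift that moves O1 to C7a (inversion) and the carboxylate to C4a, closing both rings. The step exploits the vicinal, anti-disposed C7a–O1 and C4a–O5 bonds at the cis fusion of the dioxane and lactone rings. A B-alkyl Suzuki coupling then adds the (E,E,E)-triene.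

Key step: step 4

Assumption: the antipode of the IDPi acid that directs Re-face attack at C3 (3S) and the pseudoenantiomeric cinchona silyl ether that gives the 4R lactone are taken from a preliminary screen; both antipodes of each are available.

Step 1
Reactants: 1 dec-9-en-2-one
Product: 3 2-methoxydec-9-en-2-yl hydroperoxide (racemic), via dimethyl ketal 2 (not isolated)
Conditions: HC(OMe)3, MeOH, TsOH (cat.), rt; evaporate; H2O2 (anhydrous, in Et2O, 1.2 equiv), TsOH (cat.), 0 °C
Reagents that add atoms: trimethyl orthoformate COC(OC)OC; hydrogen peroxide OO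
Why: Acid-catalysed ketalisation followed by transketalisation of the ketal with H2O2 (perhydrolysis to a 1-methoxyalkyl hydroperoxide) should stop at mono-exchange with a small excess of H2O2 at 0 °C; the new centre is racemic and is erased in step 4, and the remote alkene is inert.

Step 2
Reactants: 3 2-methoxydec-9-en-2-yl hydroperoxide
Product: 4 triethyl[(2-methoxydec-9-en-2-yl)peroxy]silane (racemic)
Conditions: Et3SiCl, imidazole, DMF, 0 °C
Reagents that add atoms: chlorotriethylsilane CC[Si](Cl)(CC)CC
Why: O-Silylation of a hydroperoxide with a chlorosilane and imidazole is standard and leaves the acid-labile ketal and the O–O bond untouched under these basic conditions.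

Step 3
Reactants: 5 methacrolein; 6 acetyl chloride
Product: 7 (4R)-4-(prop-1-en-2-yl)oxetan-2-one
Conditions: iPr2NEt, O-trimethylsilylquinine (10 mol %), LiClO4, CH2Cl2–Et2O, −78 °C, slow addition of 6
Reagents that add atoms: none
Why: In the acyl halide–aldehyde cyclocondensation (ketene–aldehyde [2+2]) the alkaloid-bound acetyl ammonium enolate adds to the LiClO4-activated aldehyde and lactonises, the alkaloid shielding one enolate face so that C4 is set as R; low temperature and slow addition should hold back polymerisation of the enal.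

Step 4
Reactants: 4 triethyl[(2-methoxydec-9-en-2-yl)peroxy]silane; 7 (4R)-4-(prop-1-en-2-yl)oxetan-2-one (1.5 equiv)
Product: 9 (3S,4aS,7aS)-3,4a-dimethyl-3-(oct-7-en-1-yl)tetrahydrofuro[3,2-c][1,2]dioxin-6(3H)-one, via dioxolane β-lactone 8 (not isolated)
Conditions: BINOL-derived N-triflyl imidodiphosphorimidate (IDPi) acid (5 mol %), allyl-SiMe3 (5 mol %, presilylation), CH2Cl2, −78 °C, then −20 °C
Reagents that add atoms: none
Why: Proposed new method: the silylated IDPi abstracts methoxide from 4 and the resulting silylperoxycarbenium ion, held in the chiral anion pocket, is attacked on its Re face by the isopropenyl CH2 of 7 (C4–C3 bond, 3S under catalyst control), the closest known reactions being the IDPi-catalysed Mukaiyama aldol of methyl alkyl ketones, which tells methyl from n-alkyl, and the peroxycarbenium–alkene [3+2] annulation of silylperoxy ketals. The C4a cation is captured by the silylperoxy oxygen (five-membered closure, endo with respect to the former alkene) to give dioxolane 8 and to return the silylium ion. On warming, silylium activation of the lactone carbonyl triggers a type-one dyotropic shift in which O1 migrates from C4a to C7a through a three-membered peroxonium ion, antiperiplanar to the departing acyloxy group (this expansion closes the dioxane ring), while the carboxylate closes the γ-lactone at C4a by 5-exo-tet opening of that ion; the models are the Lewis-acid dyotropic β-lactone to γ-lactone expansion and the peroxonium 1,2-dioxolane to 1,2-dioxane expansion. Both shifts invert, so 4R of 7 becomes 7aS, the stereocentre of 7 thus controlling C7a. The step needs Re-face selectivity at C3 (catalyst), cation capture anti to the lactone CH2 to give the dioxolane epimer 8 (the other epimer is expected to re-ionise under the silylium catalyst), and attack by the 1,1-disubstituted alkene of 7 instead of the less nucleophilic monosubstituted chain alkene (7 in excess). Relief of β-lactone strain should make the final shift irreversible.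

Step 5
Reactants: 10 (2E,4E)-hepta-2,4-dienal
Product: 11 (1E,3E,5E)-1-iodoocta-1,3,5-triene
Conditions: CrCl2, CHI3, THF–1,4-dioxane, 0 °C, dark; used at once
Reagents that add atoms: iodoform IC(I)I
Why: In the Takai olefination the geminal dichromium carbenoid from CHI3 adds to the aldehyde and eliminates to the E-alkenyl iodide, and the 2E,4E diene is not touched.

Step 6
Reactants: 9 (3S,4aS,7aS)-3,4a-dimethyl-3-(oct-7-en-1-yl)tetrahydrofuro[3,2-c][1,2]dioxin-6(3H)-one; 11 (1E,3E,5E)-1-iodoocta-1,3,5-triene
Product: 13 (3S,4aS,7aS)-3-[(9E,11E,13E)-hexadeca-9,11,13-trien-1-yl]-3,4a-dimethyltetrahydrofuro[3,2-c][1,2]dioxin-6(3H)-one, via B-alkyl-9-BBN 12 (not isolated)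
Conditions: 9-BBN-H, THF, 0 °C to rt; then 11, Pd(dppf)Cl2 (5 mol %), AsPh3, K3PO4 (3 M aq.), DMF, rt, dark
Reagents that add atoms: 9-borabicyclo[3.3.1]nonane B1C2CCCC1CCC2 (boron group of 12 only, no atoms in 13)
Why: Anti-Markovnikov hydroboration of the only alkene with 9-BBN (lactone and dialkyl peroxide are inert to R2BH at room temperature) followed by B-alkyl Suzuki–Miyaura coupling, which retains the iodide geometry, should give the all-E triene; room temperature, dppf/AsPh3 and phosphate base are chosen to spare the O–O bond and the β-peroxy lactone.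

**Compound list**

1 | dec-9-en-2-one | CC(=O)CCCCCCC=C | starting material
2 | 9,9-dimethoxydec-1-ene | COC(C)(OC)CCCCCCC=C | intermediate
3 | 2-methoxydec-9-en-2-yl hydroperoxide (racemic) | COC(C)(OO)CCCCCCC=C | intermediate
4 | triethyl[(2-methoxydec-9-en-2-yl)peroxy]silane (racemic) | COC(C)(OO[Si](CC)(CC)CC)CCCCCCC=C | intermediate
5 | methacrolein (2-methylprop-2-enal) | CC(=C)C=O | starting material
6 | acetyl chloride | CC(=O)Cl | starting material
7 | (4R)-4-(prop-1-en-2-yl)oxetan-2-one | CC(=C)[C@H]1CC(=O)O1 | intermediate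
8 | (4R)-4-[(3R,5S)-3,5-dimethyl-5-(oct-7-en-1-yl)-1,2-dioxolan-3-yl]oxetan-2-one | C=CCCCCCC[C@@]1(C)C[C@](C)([C@H]2CC(=O)O2)OO1 | intermediate
9 | (3S,4aS,7aS)-3,4a-dimethyl-3-(oct-7-en-1-yl)tetrahydrofuro[3,2-c][1,2]dioxin-6(3H)-one | C=CCCCCCC[C@@]1(C)C[C@]2(C)OC(=O)C[C@@H]2OO1 | intermediate
10 | (2E,4E)-hepta-2,4-dienal | CC/C=C/C=C/C=O | starting material
11 | (1E,3E,5E)-1-iodoocta-1,3,5-triene | CC/C=C/C=C/C=C/I | intermediate
12 | 9-{8-[(3S,4aS,7aS)-3,4a-dimethyl-6-oxotetrahydrofuro[3,2-c][1,2]dioxin-3-yl]octyl}-9-borabicyclo[3.3.1]nonane | B1(C2CCCC1CCC2)CCCCCCCC[C@@]3(C)C[C@]4(C)OC(=O)C[C@@H]4OO3 | intermediate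
13 | (3S,4aS,7aS)-3-[(9E,11E,13E)-hexadeca-9,11,13-trien-1-yl]-3,4a-dimethyltetrahydrofuro[3,2-c][1,2]dioxin-6(3H)-one | CC/C=C/C=C/C=C/CCCCCCCC[C@@]1(C)C[C@]2(C)OC(=O)C[C@@H]2OO1 | target

**Count.** Total steps: 6. Longest linear sequence: 4 steps (steps 1, 2, 4, 6).

**Steps most likely to fail**

1. Step 4. The ion pair may discriminate the two faces of C3 poorly, so that both C3 epimers form. The sequence may also stop at dioxolane 8, or acid-induced O–O heterolysis with carbon-to-oxygen migration (Criegee-type) may outrun the dyotropic shift. The C4a cation may be captured on the other face. The fallback uses only known reaction types, delivers the peroxide oxygen by SN2 instead of by the cation relay, and sets C3 without control. It sets out from 4 and 6 and comes back to the route at 9. Commercial 2-[(trimethylsilyl)methyl]prop-2-en-1-ol is oxidised with MnO2 to 2-[(trimethylsilyl)methyl]prop-2-enal F1. Cyclocondensation of F1 with 6 under the conditions of step 3 should give (4R)-4-[3-(trimethylsilyl)prop-1-en-2-yl]oxetan-2-one F2. Hosomi–Sakurai allylation of peroxyketal 4 with F2 (TiCl4, CH2Cl2, −78 °C) should give (4R)-4-{4-methyl-4-[(triethylsilyl)peroxy]dodeca-1,11-dien-2-yl}oxetan-2-one F3 as both epimers at the peroxide carbon. HF·pyridine frees (4R)-4-(4-hydroperoxy-4-methyldodeca-1,11-dien-2-yl)oxetan-2-one F4. Cs2CO3 in DMF then closes the dioxane by 6-exo-tet SN2 opening of the β-lactone at its alkyl carbon with inversion, giving 2-[(3S)-6-methyl-4-methylidene-6-(oct-7-en-1-yl)-1,2-dioxan-3-yl]acetic acid F5. TsOH-catalysed Markovnikov lactonisation onto the exocyclic alkene should give cis-fused 9 together with its (3R,4aS,7aS)-epimer F6, and the two are separated by chromatography.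

2. Step 6. Zerovalent palladium or the arsine may cleave the O–O bond, the aqueous base may open the lactone or start a retro-oxa-Michael reaction, and the trienyl iodide may isomerise or decay before coupling. The fallback is palladium-free and builds the triene by olefination. It sets out from 9 and 10 and comes back at 13. Linear-selective hydroformylation of 9 (Rh(acac)(CO)2, BiPhePhos, CO/H2, toluene, 60 °C) should give 9-[(3S,4aS,7aS)-3,4a-dimethyl-6-oxotetrahydrofuro[3,2-c][1,2]dioxin-3-yl]nonanal F7. Aldehyde 10 is reduced with NaBH4 in MeOH to (2E,4E)-hepta-2,4-dien-1-ol F8, which Ph3P·HBr converts into [(2E,4E)-hepta-2,4-dien-1-yl]triphenylphosphonium bromide F9. Wittig reaction of F7 with the ylide of F9 (NaN(SiMe3)2, THF, −78 °C) should give 13 mixed with its (9Z,11E,13E)-isomer F10. Catalytic I2 in the dark then equilibrates the new double bond to give all-E 13.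

3. Step 3. The α-branched enal may polymerise, ketene may dimerise, and the enantioselectivity may be low. The fallback replaces the [2+2] by an auxiliary-controlled acetate aldol and a separate lactonisation. It sets out from 5 and comes back at 7. (R)-2-Hydroxy-1,2,2-triphenylethyl acetate ((R)-HYTRA), doubly deprotonated with LiN(iPr)2 in THF at −78 °C, adds to 5 to give (1R)-2-hydroxy-1,2,2-triphenylethyl (3R)-3-hydroxy-4-methylpent-4-enoate F11; the 3R sense is expected by analogy with 2-methylpropanal. KOH in MeOH–H2O gives (3R)-3-hydroxy-4-methylpent-4-enoic acid F12 and returns the auxiliary diol. PhSO2Cl in pyridine at 0 °C activates the carboxyl group and closes the β-lactone with retention at the carbinol carbon to give 7.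

**Further compounds**

F1 | step 4 | 2-[(trimethylsilyl)methyl]prop-2-enal | C[Si](C)(C)CC(=C)C=O
F2 | step 4 | (4R)-4-[3-(trimethylsilyl)prop-1-en-2-yl]oxetan-2-one | C[Si](C)(C)CC(=C)[C@H]1CC(=O)O1
F3 | step 4 | (4R)-4-{4-methyl-4-[(triethylsilyl)peroxy]dodeca-1,11-dien-2-yl}oxetan-2-one (both epimers at the peroxide carbon) | C=CCCCCCCC(C)(OO[Si](CC)(CC)CC)CC(=C)[C@H]1CC(=O)O1
F4 | step 4 | (4R)-4-(4-hydroperoxy-4-methyldodeca-1,11-dien-2-yl)oxetan-2-one (both epimers at the peroxide carbon) | C=CCCCCCCC(C)(OO)CC(=C)[C@H]1CC(=O)O1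
F5 | step 4 | 2-[(3S)-6-methyl-4-methylidene-6-(oct-7-en-1-yl)-1,2-dioxan-3-yl]acetic acid (both C6 epimers) | C=CCCCCCCC1(C)CC(=C)[C@H](CC(=O)O)OO1
F6 | step 4 | (3R,4aS,7aS)-3,4a-dimethyl-3-(oct-7-en-1-yl)tetrahydrofuro[3,2-c][1,2]dioxin-6(3H)-one | C=CCCCCCC[C@]1(C)C[C@]2(C)OC(=O)C[C@@H]2OO1
F7 | step 6 | 9-[(3S,4aS,7aS)-3,4a-dimethyl-6-oxotetrahydrofuro[3,2-c][1,2]dioxin-3-yl]nonanal | O=CCCCCCCCC[C@@]1(C)C[C@]2(C)OC(=O)C[C@@H]2OO1
F8 | step 6 | (2E,4E)-hepta-2,4-dien-1-ol | CC/C=C/C=C/CO
F9 | step 6 | [(2E,4E)-hepta-2,4-dien-1-yl]triphenylphosphonium bromide | CC/C=C/C=C/C[P+](c1ccccc1)(c1ccccc1)c1ccccc1.[Br-]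
F10 | step 6 | (3S,4aS,7aS)-3-[(9Z,11E,13E)-hexadeca-9,11,13-trien-1-yl]-3,4a-dimethyltetrahydrofuro[3,2-c][1,2]dioxin-6(3H)-one | CC/C=C/C=C/C=C\CCCCCCCC[C@@]1(C)C[C@]2(C)OC(=O)C[C@@H]2OO1
F11 | step 3 | (1R)-2-hydroxy-1,2,2-triphenylethyl (3R)-3-hydroxy-4-methylpent-4-enoate | CC(=C)[C@H](O)CC(=O)O[C@H](c1ccccc1)C(O)(c1ccccc1)c1ccccc1
F12 | step 3 | (3R)-3-hydroxy-4-methylpent-4-enoic acid | CC(=C)[C@H](O)CC(=O)O
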